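## Structural features

The target is a flavone: benzene ring A is fused to 4-pyranone ring C (a 4H-chromen-4-one), and the 2,4-dihydroxyphenyl ring B is joined to C2 by a single aryl–vinyl bond. Every carbon of ring A carries oxygen (5-OH, 6-, 7- and 8-OMe, O1 at C8a) except C4a, and ring C carries a methoxy group at C3. The molecule has no stereocentre; the only stereochemical question in the route is the geometry of the acyclic C2=C3 alkene before ring C is closed. The fragile parts are the three free phenols on electron-rich rings, which oxidise easily under base, and the methyl ethers at C3 and C6, which lie next to chelating sites and can be lost to strong Lewis acids. The real difficulty is twofold: building a hexasubstituted ring A with the oxygen pattern in the right place, and finishing with exactly three hydroxyls (C5, C2', C4') free beside four methyl ethers. The key step exploits the fact that a 2,3,4,5-tetramethoxyphenoxy group has a single hydrogen-bearing ring carbon, the future C4a, ortho to the oxygen that becomes O1. An acyl carbon (the future C4) tethered to that oxygen through C2 and C3 can therefore form the C4–C4a bond only at that position. The 5-OH is told apart at the end because it alone forms a six-membered chelate with the C4 carbonyl.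

## Logic of the disconnections

**18 to 16 (through 17).** Three oxygen–alkyl bonds are cut: O5–CH3 and the two O–CH(CH3)2 bonds at O2' and O4'. This removes every free phenol from the ring-forming stages and makes ring A a uniform tetramethoxy unit that can come from a symmetrical arene. The forward step must cleave two secondary alkyl ethers and exactly one of five methyl ethers, which relies on chelation of boron between the C4 carbonyl and O5.

**16 to 14 (through 15).** The C4–C4a bond is cut, opening ring C to an acrylic acid that still holds O1, C2, C3 and both aryl groups. The cut is placed here because C4a is the only free carbon of ring A, so the regiochemistry of the return reaction is fixed by substitution. The forward step needs the carboxyl group cis to the aryloxy group, and it needs ring A carbon to win over ring B, both over C6' and over the ether oxygen O2'.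

**14 to 13.** The carboxyl O–H is traced back to an O–CH3 ester, so that the acid is only unmasked immediately before the closure. The forward saponification must leave the enol ether and the alkene geometry alone.

**13 to 12 and 4.** The vinyl carbon–oxygen bond that becomes C2–O1 is cut, splitting the molecule into a ring A phenol and a ring B acrylate. This is the convergent joint of the synthesis. The forward step requires the phenoxide of 4 to attack carbon and not sulfur, and to do so with retention of geometry.

**12 to 11.** The O–S bond is cut, returning the enol sulfonate to a β-keto ester. The forward step must sulfonylate the ketone oxygen, with the ester cis to the new leaving group.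

**11 to 7 and 8 (through 9 and 10).** The C–C bond between the ketone carbonyl and the methoxy-bearing carbon (the future C2–C3 bond) is cut. This gives an aroyl electrophile and a two-carbon ester that already carries the C3 methoxy group. The forward step must be a clean crossed acylation of an ester enolate without self-condensation.

**7 to 5 (through 6).** The two aryl O–isopropyl bonds are cut, leading back to a commodity dihydroxy acid. The forward step must alkylate the hydrogen-bonded ortho hydroxyl as well as the para one.

**4 to 1 (through 2 and 3).** The aryl C–O(H) bond is cut, leading back to a symmetrical tetra-ether whose two ring hydrogens are equivalent. The forward step must replace one of them by oxygen without over-oxidising a very electron-rich phenol.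

## Other disconnections considered

**Alternative 1:** The cut is C3–C4. In the forward direction a carbene catalyst would turn the aromatic formyl group of dialdehyde A1 into an acyl anion equivalent that adds to the aliphatic formyl group, closing ring C as the 3-hydroxychroman-4-one A2. Dehydrogenation to flavonol A3, O-methylation at C3, debenzylation and 5-O-demethylation would then lead to 18.

- In its favour: the C4 carbonyl and the C3 oxygen appear together under nearly neutral, metal-free conditions. No electrophilic aromatic substitution is involved, so the ortho oxygen of ring B cannot compete as a nucleophile. On that chemoselectivity point it is the equal or the better of the chosen plan.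
- Against it: A1 is an α-aryloxy aldehyde. If the carbene adds to that formyl group instead, the aryloxide is expected to be expelled, which destroys the tether. A1 is also easily enolised and hard to prepare and store.
- Comparison: two stereocentres are made in A2 only to be erased. Three to four steps follow the key step, against one in the chosen plan. The final distinction of the 5-oxygen still has to be solved by the same chelation-controlled demethylation. The alternative is longer and mechanistically less secure.

**Alternative 2:** The cuts are C1'–C2' and C5'–C6' of ring B. In the forward direction 2-ethynylchromone A4 and the bis-silyloxy diene A5 would combine in a (4+2) cycloaddition, and loss of methanol and the silyl groups on acidic work-up would give the free resorcinol A6. The polarity match places the nucleophilic CH2 terminus of A5 on the terminal alkyne carbon, so the hydroxyls should land at C2' and C4'.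

- In its favour: ring B arrives unprotected, which is better than the chosen plan in protecting-group economy. The endgame is one selective 5-O-demethylation, equal in length to the chosen one and simpler in that no isopropyl ethers have to be removed at the same time.
- Against it: the hard part of the molecule, the fully oxygenated ring A fused to a 3-methoxypyranone, is not addressed. A4 still needs a ring C construction of its own, now in the presence of a sensitive conjugated alkyne. A4 also offers the chromone C2 position as a competing site for conjugate attack by the very nucleophilic A5.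
- Comparison: the cycloaddition is mechanistically sound, but the overall count would exceed that of the chosen plan because the preparation of A4 is at least as long as the preparation of 16.

**Alternative 3:** The cut is C5–C4a (with C8–C8a formed one step earlier). Metalated pyranone A7 would be added to dimethyl squarate A8 to give the cyclobutenone adduct A9. Heating A9 should trigger a four-electron ring opening and a six-electron closure onto the pyranone C–H carbon, giving the 5,8-hydroquinone A10. Methylation of the unchelated 8-OH and hydrogenolysis of the benzyl ethers would finish the synthesis.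

- In its favour: the 5-OH is delivered directly and is told apart from the 8-OH by hydrogen bonding. No selective demethylation is needed, and on this point it is better than the chosen plan. The thermal steps are neutral, and the regiochemistry is fixed by connectivity, which is the equal of the chosen plan.
- Against it: A7 is not a commodity, and metalating it next to the ring oxygen without addition to, or opening of, the pyranone is uncertain. The para-hydroquinone unit of A10 is expected to oxidise readily in air. Two steps follow the key step, against one.
- Comparison: counting the preparation of A7, this route is clearly longer than the chosen plan.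

Key step: step 7

Remark on the chemistry (assumption): in acid 14 the E descriptor means carboxyl cis to the aryloxy group, which is the geometry the closure needs. In the Z isomer the ether oxygen O2' of ring B, and not only C6', is within reach of the acyl carbon, so the conditions of steps 4 to 7 are chosen to keep the E geometry and to leave the isopropyl ethers intact.

## Route

**Step 1**
Reactants: 1 1,2,3,4-tetramethoxybenzene
Product: 4 2,3,4,5-tetramethoxyphenol, via aryllithium 2 (not isolated), via lithium aryltrimethoxyborate 3 (not isolated)
Conditions: n-BuLi, TMEDA, THF, 0 °C; B(OMe)3, −78 °C → rt; AcOH, 30% H2O2, 0 °C → rt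
Reagents that add atoms: hydrogen peroxide, OO
Why: Directed ortho-metalation followed by boronate oxidation: the two ring hydrogens of 1 are equivalent and each lies ortho to a lithium-coordinating methoxy group, so a single aryllithium 2 should form; borylation to 3 and peroxide-induced 1,2-migration of the aryl group from boron to oxygen place the hydroxyl exactly at the metalated carbon, and no stereocentre is involved.

**Step 2**
Reactants: 5 2,4-dihydroxybenzoic acid
Product: 7 2,4-di(propan-2-yloxy)benzoic acid, via propan-2-yl 2,4-di(propan-2-yloxy)benzoate 6 (not isolated)
Conditions: 2-bromopropane (4 equiv), K2CO3, DMSO, 60 °C; then aq KOH, 90 °C; then aq HCl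
Reagents that add atoms: 2-bromopropane, CC(C)Br; potassium hydroxide, [K+].[OH-] (its oxygen becomes one carboxyl oxygen)
Why: Williamson etherification and carboxylate alkylation in a dipolar aprotic solvent should alkylate all three acidic sites (the hydrogen-bonded ortho hydroxyl last, hence heat and excess bromide); saponification in the same flask then cleaves only the ester of 6, because aryl isopropyl ethers are inert to hydroxide.

**Step 3**
Reactants: 7 2,4-di(propan-2-yloxy)benzoic acid; 8 methyl methoxyacetate
Product: 11 methyl 3-[2,4-di(propan-2-yloxy)phenyl]-2-methoxy-3-oxopropanoate (racemic), via 2,4-di(propan-2-yloxy)benzoyl chloride 9 (not isolated), via lithium enolate of methyl methoxyacetate 10 (not isolated)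
Conditions: 7, (COCl)2, cat. DMF, CH2Cl2, 0 °C → rt, evaporate; separately 8 (2.2 equiv), LiN(iPr)2 (2.2 equiv), THF, −78 °C; add crude 9, −78 → −20 °C; aq NH4Cl
Reagents that add atoms: none
Why: Crossed Claisen condensation (C-acylation of an ester enolate): acid chloride 9 is far more electrophilic than any ester present, and two equivalents of enolate 10 are used because 11 is deprotonated as it forms, which also protects it from a second acylation; the stereocentre at the methoxy-bearing carbon forms racemic and is removed in step 4.

**Step 4**
Reactants: 11 methyl 3-[2,4-di(propan-2-yloxy)phenyl]-2-methoxy-3-oxopropanoate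
Product: 12 methyl (E)-3-[2,4-di(propan-2-yloxy)phenyl]-2-methoxy-3-(trifluoromethanesulfonyloxy)prop-2-enoate
Conditions: NaH, Et2O, 0 °C → rt; Tf2O, −78 → 0 °C
Reagents that add atoms: trifluoromethanesulfonic anhydride, O=S(=O)(OS(=O)(=O)C(F)(F)F)C(F)(F)F
Why: O-sulfonylation of a β-keto ester enolate: in a weakly coordinating solvent the sodium enolate is held as a six-membered chelate between the ketone and ester oxygens, so triflation of the ketone oxygen should place the triflate cis to the ester, which is the E isomer by the sequence rules.

**Step 5**
Reactants: 12 methyl (E)-3-[2,4-di(propan-2-yloxy)phenyl]-2-methoxy-3-(trifluoromethanesulfonyloxy)prop-2-enoate; 4 2,3,4,5-tetramethoxyphenol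
Product: 13 methyl (E)-3-[2,4-di(propan-2-yloxy)phenyl]-2-methoxy-3-(2,3,4,5-tetramethoxyphenoxy)prop-2-enoate
Conditions: Cs2CO3, DMF, argon, rt → 50 °C
Reagents that add atoms: none
Why: Nucleophilic vinylic substitution by addition–elimination, the reaction type of phenoxides with β-chloro- and β-sulfonyloxy-acrylates: the triflate-bearing carbon of 12 is activated by the ester, the cesium phenoxide adds there, and triflate should leave from the ester enolate faster than the central bond rotates, so the geometry is expected to be retained.

**Step 6**
Reactants: 13 methyl (E)-3-[2,4-di(propan-2-yloxy)phenyl]-2-methoxy-3-(2,3,4,5-tetramethoxyphenoxy)prop-2-enoate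
Product: 14 (E)-3-[2,4-di(propan-2-yloxy)phenyl]-2-methoxy-3-(2,3,4,5-tetramethoxyphenoxy)prop-2-enoic acid
Conditions: LiOH·H2O, THF–MeOH–H2O, rt → 40 °C; then 1 M HCl to pH 3, 0 °C
Reagents that add atoms: lithium hydroxide, [Li+].[OH-] (its oxygen becomes one carboxyl oxygen)
Why: Saponification by acyl–oxygen cleavage, as used for β-aryloxyacrylic esters in the Ruhemann sequence; the crowded, donor-substituted β-carbon should resist conjugate attack by hydroxide, and cold, brief acidification liberates the acid without exposing the push–pull alkene to strong acid.

**Step 7**
Reactants: 14 (E)-3-[2,4-di(propan-2-yloxy)phenyl]-2-methoxy-3-(2,3,4,5-tetramethoxyphenoxy)prop-2-enoic acid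
Product: 16 2-[2,4-di(propan-2-yloxy)phenyl]-3,5,6,7,8-pentamethoxy-4H-chromen-4-one, via mixed trifluoroacetic anhydride 15 (not isolated)
Conditions: (CF3CO)2O (3 equiv), CH2Cl2 (about 0.02 M), 0 °C → rt
Reagents that add atoms: none
Why: Ruhemann-type intramolecular Friedel–Crafts acylation: (CF3CO)2O converts the acid into mixed anhydride 15, which reacts as such or as the derived oxygen-stabilised acylium ion with the ring A carbon lying cis to it across the C2=C3 bond, and loss of the proton from the arenium ion gives the chromone and trifluoroacetic acid. The closest known reaction types are the acid-mediated cyclisation of β-aryloxycinnamic and β-aryloxyacrylic acids to flavones and chromones and the anhydride-mediated closure of 2-aryloxybenzoic acids to xanthones. Ring C closes in a six-membered mode in which the acyl carbon is attacked with its C=O outside the new ring (6-exo-trig at the carbonyl) while the attacked arene bond is endocyclic; no stereocentre is created. Regioselectivity on ring A needs no control, because the attacked carbon is the only one bearing hydrogen and it is activated by the ortho ether oxygen, an ortho methoxy group and a para methoxy group. The selectivity that must be secured is ring A carbon against two sites of ring B: C6', which is meta to both isopropoxy groups and would give a five-membered indenone, and the ether oxygen O2', which in the Z isomer could lactonise to a coumarin with loss of its isopropyl group. The E geometry of 14 keeps the acyl carbon away from ring B, and the mild anhydride activation at 0 °C without strong protic acid leaves the isopropyl ethers intact, so attack by O2' should stay reversible and unproductive while C-acylation of the electron-rich ring A carbon is irreversible. Any Z isomer present can equilibrate through the push–pull alkene under the trifluoroacetic acid released and is then drained through the E isomer. Intermolecular acylation of ring B is suppressed by the high dilution.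

**Step 8**
Reactants: 16 2-[2,4-di(propan-2-yloxy)phenyl]-3,5,6,7,8-pentamethoxy-4H-chromen-4-one
Product: 18 5,2',4'-trihydroxy-3,6,7,8-tetramethoxyflavone [2-(2,4-dihydroxyphenyl)-5-hydroxy-3,6,7,8-tetramethoxy-4H-chromen-4-one], via tris(dichloroboryl) ether 17 (not isolated)
Conditions: BCl3 (1 M in CH2Cl2, 6 equiv), CH2Cl2, −78 → 0 °C; then H2O
Reagents that add atoms: none
Why: Lewis-acid ether cleavage: BCl3 removes secondary alkyl aryl ethers at low temperature and, held in a six-membered chelate between the C4 carbonyl and O5, cleaves the peri 5-methyl ether, while the unchelated 6-, 7- and 8-methyl ethers and the 3-methyl ether (which could form only a five-membered chelate) should persist at or below 0 °C; hydrolysis of 17 on work-up releases 18.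

## Compound list

1 | 1,2,3,4-tetramethoxybenzene | COc1ccc(OC)c(OC)c1OC | starting material
2 | (2,3,4,5-tetramethoxyphenyl)lithium | [Li]c1cc(OC)c(OC)c(OC)c1OC | intermediate
3 | lithium trimethoxy(2,3,4,5-tetramethoxyphenyl)borate | [Li+].CO[B-](OC)(OC)c1cc(OC)c(OC)c(OC)c1OC | intermediate
4 | 2,3,4,5-tetramethoxyphenol | COc1cc(O)c(OC)c(OC)c1OC | intermediate
5 | 2,4-dihydroxybenzoic acid | O=C(O)c1ccc(O)cc1O | starting material
6 | propan-2-yl 2,4-di(propan-2-yloxy)benzoate | CC(C)OC(=O)c1ccc(OC(C)C)cc1OC(C)C | intermediate
7 | 2,4-di(propan-2-yloxy)benzoic acid | CC(C)Oc1ccc(C(=O)O)c(OC(C)C)c1 | intermediate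
8 | methyl methoxyacetate | COCC(=O)OC | starting material
9 | 2,4-di(propan-2-yloxy)benzoyl chloride | CC(C)Oc1ccc(C(=O)Cl)c(OC(C)C)c1 | intermediate
10 | lithium enolate of methyl methoxyacetate (lithium 1,2-dimethoxyethenolate, drawn as the chelated isomer with OLi cis to the 2-methoxy group) | CO/C=C(/OC)O[Li] | intermediate
11 | methyl 3-[2,4-di(propan-2-yloxy)phenyl]-2-methoxy-3-oxopropanoate (racemic) | COC(=O)C(OC)C(=O)c1ccc(OC(C)C)cc1OC(C)C | intermediate
12 | methyl (E)-3-[2,4-di(propan-2-yloxy)phenyl]-2-methoxy-3-(trifluoromethanesulfonyloxy)prop-2-enoate | COC(=O)/C(OC)=C(/c1ccc(OC(C)C)cc1OC(C)C)OS(=O)(=O)C(F)(F)F | intermediate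
13 | methyl (E)-3-[2,4-di(propan-2-yloxy)phenyl]-2-methoxy-3-(2,3,4,5-tetramethoxyphenoxy)prop-2-enoate | COC(=O)/C(OC)=C(/c1ccc(OC(C)C)cc1OC(C)C)Oc1cc(OC)c(OC)c(OC)c1OC | intermediate
14 | (E)-3-[2,4-di(propan-2-yloxy)phenyl]-2-methoxy-3-(2,3,4,5-tetramethoxyphenoxy)prop-2-enoic acid | OC(=O)/C(OC)=C(/c1ccc(OC(C)C)cc1OC(C)C)Oc1cc(OC)c(OC)c(OC)c1OC | intermediate
15 | (E)-3-[2,4-di(propan-2-yloxy)phenyl]-2-methoxy-3-(2,3,4,5-tetramethoxyphenoxy)prop-2-enoic trifluoroacetic anhydride | O=C(OC(=O)C(F)(F)F)/C(OC)=C(/c1ccc(OC(C)C)cc1OC(C)C)Oc1cc(OC)c(OC)c(OC)c1OC | intermediate
16 | 2-[2,4-di(propan-2-yloxy)phenyl]-3,5,6,7,8-pentamethoxy-4H-chromen-4-one | COc1c(OC)c(OC)c2c(=O)c(OC)c(-c3ccc(OC(C)C)cc3OC(C)C)oc2c1OC | intermediate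
17 | 2-[2,4-bis(dichloroboryloxy)phenyl]-5-(dichloroboryloxy)-3,6,7,8-tetramethoxy-4H-chromen-4-one | COc1c(OC)c(OB(Cl)Cl)c2c(=O)c(OC)c(-c3ccc(OB(Cl)Cl)cc3OB(Cl)Cl)oc2c1OC | intermediate
18 | 5,2',4'-trihydroxy-3,6,7,8-tetramethoxyflavone | COc1c(OC)c(O)c2c(=O)c(OC)c(-c3ccc(O)cc3O)oc2c1OC | target

## Step count and least certain steps

Total step count: 8. Longest linear sequence: 7 steps (steps 2 to 8, from 5). The ring A branch (step 1) joins at step 5.

**Step 7 (key step).** The most likely failure is diversion of the activated acid. After E/Z isomerisation the acyl group could be captured by O2' with loss of the isopropyl group (lactonisation). Alternatively, the donor-stabilised acyl group may ionise too sluggishly, so that the acid is recovered or degrades on forcing.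

Fallback: ring C is built by a Baker–Venkataraman sequence, setting out from 4 and 9 and returning at 16.
- Phenol 4 is heated with methoxyacetic acid in BF3·OEt2 (Fries-type ortho-acylation at its only free position) to give 1-(2-hydroxy-3,4,5,6-tetramethoxyphenyl)-2-methoxyethan-1-one F1.
- F1 is esterified with acid chloride 9 in pyridine to give 2-(methoxyacetyl)-3,4,5,6-tetramethoxyphenyl 2,4-di(propan-2-yloxy)benzoate F2.
- LiN(SiMe3)2 in THF induces the acyl transfer to 1-[2,4-di(propan-2-yloxy)phenyl]-3-(2-hydroxy-3,4,5,6-tetramethoxyphenyl)-2-methoxypropane-1,3-dione F3.
- Cyclodehydration of F3 with catalytic H2SO4 in AcOH should give 16.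

**Step 5.** The most likely failure is attack of the phenoxide at sulfur, which transfers the triflyl group and returns the enolate of 11. The other possibility is no addition at all, because the β-carbon is crowded and conjugated to a donor aryl ring.

Fallback: the uncatalysed substitution is replaced by a palladium-catalysed C–O cross-coupling, setting out from 11 and returning at 13.
- 11 is converted with NaH and nonafluorobutanesulfonyl fluoride into methyl (E)-3-[2,4-di(propan-2-yloxy)phenyl]-2-methoxy-3-(nonafluorobutanesulfonyloxy)prop-2-enoate F4, which is sturdier towards sulfonyl transfer.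
- F4 is coupled with 4 using the zerovalent palladium complex Pd2(dba)3, 2-di-tert-butylphosphino-2',4',6'-triisopropylbiphenyl and K3PO4 in toluene at 80 °C. This is the known aryl enol ether synthesis from enol sulfonates and phenols, and it does not depend on the electrophilicity of the β-carbon.

**Step 8.** The most likely failure is over-cleavage: once boron is chelated at O5 and the C4 carbonyl, the neighbouring 6-methyl ether or the 3-methyl ether may also be lost. If the reaction is stopped early to avoid this, the hindered 2'-isopropyl ether may be removed incompletely.

Fallback: the two kinds of ether cleavage are separated, setting out from 16 and returning at 18.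
- MgI2·OEt2 in toluene–Et2O at 60 °C, a weak Lewis acid that acts only on the chelated position, should give 2-[2,4-di(propan-2-yloxy)phenyl]-5-hydroxy-3,6,7,8-tetramethoxy-4H-chromen-4-one F5.
- A short treatment of F5 with BCl3 at −78 °C, where only isopropyl ethers react, then gives 18.

**Step 1.** The most likely failures are incomplete lithiation (the aryllithium is also consumed slowly by THF at 0 °C) and over-oxidation of the very electron-rich phenol by excess peroxide.

Fallback: the one-pot sequence is replaced by formylation and oxidation, setting out from 1 and returning at 4.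
- Vilsmeier–Haack formylation of 1 (POCl3, DMF) gives 2,3,4,5-tetramethoxybenzaldehyde F6.
- Baeyer–Villiger (Dakin-type) oxidation of F6 with mCPBA in CH2Cl2 gives 2,3,4,5-tetramethoxyphenyl formate F7.
- Hydrolysis of F7 with KOH in MeOH–H2O gives 4.

## Further compounds

F1 | step 7 | 1-(2-hydroxy-3,4,5,6-tetramethoxyphenyl)-2-methoxyethan-1-one | COCC(=O)c1c(O)c(OC)c(OC)c(OC)c1OC
F2 | step 7 | 2-(methoxyacetyl)-3,4,5,6-tetramethoxyphenyl 2,4-di(propan-2-yloxy)benzoate | COCC(=O)c1c(OC(=O)c2ccc(OC(C)C)cc2OC(C)C)c(OC)c(OC)c(OC)c1OC
F3 | step 7 | 1-[2,4-di(propan-2-yloxy)phenyl]-3-(2-hydroxy-3,4,5,6-tetramethoxyphenyl)-2-methoxypropane-1,3-dione (racemic) | COC(C(=O)c1ccc(OC(C)C)cc1OC(C)C)C(=O)c1c(O)c(OC)c(OC)c(OC)c1OC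
F4 | step 5 | methyl (E)-3-[2,4-di(propan-2-yloxy)phenyl]-2-methoxy-3-(nonafluorobutanesulfonyloxy)prop-2-enoate | COC(=O)/C(OC)=C(/c1ccc(OC(C)C)cc1OC(C)C)OS(=O)(=O)C(F)(F)C(F)(F)C(F)(F)C(F)(F)F
F5 | step 8 | 2-[2,4-di(propan-2-yloxy)phenyl]-5-hydroxy-3,6,7,8-tetramethoxy-4H-chromen-4-one | COc1c(OC)c(O)c2c(=O)c(OC)c(-c3ccc(OC(C)C)cc3OC(C)C)oc2c1OC
F6 | step 1 | 2,3,4,5-tetramethoxybenzaldehyde | O=Cc1cc(OC)c(OC)c(OC)c1OC
F7 | step 1 | 2,3,4,5-tetramethoxyphenyl formate | O=COc1cc(OC)c(OC)c(OC)c1OC
A1 | alternative 1 | 2-{1-[2,4-bis(benzyloxy)phenyl]-2-oxoethoxy}-3,4,5,6-tetramethoxybenzaldehyde (racemic) | O=CC(Oc1c(OC)c(OC)c(OC)c(OC)c1C=O)c1ccc(OCc2ccccc2)cc1OCc1ccccc1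
A2 | alternative 1 | 2-[2,4-bis(benzyloxy)phenyl]-3-hydroxy-5,6,7,8-tetramethoxychroman-4-one (diastereomer mixture) | COc1c(OC)c(OC)c2c(c1OC)OC(c1ccc(OCc3ccccc3)cc1OCc1ccccc1)C(O)C2=O
A3 | alternative 1 | 2-[2,4-bis(benzyloxy)phenyl]-3-hydroxy-5,6,7,8-tetramethoxy-4H-chromen-4-one | COc1c(OC)c(OC)c2c(=O)c(O)c(-c3ccc(OCc4ccccc4)cc3OCc3ccccc3)oc2c1OC
A4 | alternative 2 | 2-ethynyl-3,5,6,7,8-pentamethoxy-4H-chromen-4-one | C#Cc1oc2c(OC)c(OC)c(OC)c(OC)c2c(=O)c1OC
A5 | alternative 2 | 1-methoxy-1,3-bis(trimethylsilyloxy)buta-1,3-diene (alkene geometry not specified) | COC(O[Si](C)(C)C)=CC(=C)O[Si](C)(C)C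
A6 | alternative 2 | 2-(2,4-dihydroxyphenyl)-3,5,6,7,8-pentamethoxy-4H-chromen-4-one | COc1c(OC)c(OC)c2c(=O)c(OC)c(-c3ccc(O)cc3O)oc2c1OC
A7 | alternative 3 | 2-[2,4-bis(benzyloxy)phenyl]-3-methoxy-4H-pyran-4-one | COc1c(-c2ccc(OCc3ccccc3)cc2OCc2ccccc2)occc1=O
A8 | alternative 3 | dimethyl squarate (3,4-dimethoxycyclobut-3-ene-1,2-dione) | COC1=C(OC)C(=O)C1=O
A9 | alternative 3 | 4-{6-[2,4-bis(benzyloxy)phenyl]-5-methoxy-4-oxo-4H-pyran-2-yl}-4-hydroxy-2,3-dimethoxycyclobut-2-en-1-one (racemic) | COC1=C(OC)C(O)(c2cc(=O)c(OC)c(-c3ccc(OCc4ccccc4)cc3OCc3ccccc3)o2)C1=O
A10 | alternative 3 | 2-[2,4-bis(benzyloxy)phenyl]-5,8-dihydroxy-3,6,7-trimethoxy-4H-chromen-4-one | COc1c(OC)c(O)c2c(=O)c(OC)c(-c3ccc(OCc4ccccc4)cc3OCc3ccccc3)oc2c1O
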